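**Retrosynthetic overview**
1. Carbon sources are apigenin 1, which brings rings A, C and B ready-made (no ring is formed in the route), and benzyl bromide 2.
2. 1 and 2 are joined to 7-O-benzylapigenin 3: the 7-phenol is capped and the 4'-phenol is left free as the control element.
3. Key disconnection: both sulfate esters are cut at carbon–oxygen (C3–O and C3'–O), not at O–S. Compound 3 plus peroxydisulfate gives the 3-monosulfate 4 and then the bissulfate 5; the 4'-phenolate activates C3 (vinylogous para) and C3' (ortho).
4. O-Debenzylation gives the dipotassium salt 6, and K+/H+ exchange gives the target 7.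

Assumption: the target has no stereocentre, so no stereocontrol is needed; it is delivered in the drawn free-acid form by protonating its dipotassium salt, which is the better storage form.

**Step 1**
Reactants: 1 apigenin; 2 benzyl bromide (1.05 equiv)
Product: 3 7-O-benzylapigenin
Conditions: K2CO3 (1.1 equiv), DMF, 0 °C to rt, 16 h
Reagents that add atoms: none
Why: Williamson ether synthesis (SN2 O-benzylation) that is regioselective because one equivalent of K2CO3 ionises mainly the most acidic 7-OH (pKa about 7.4), while 5-OH is locked in a hydrogen bond to the C4 carbonyl and 4'-OH (pKa about 8.6) stays largely protonated; no stereocentre is formed.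

**Step 2**
Reactants: 3 7-O-benzylapigenin
Product: 5 dipotassium 7-O-benzylquercetin 3,3'-bissulfate, via potassium 7-O-benzylkaempferol 3-sulfate 4 (not isolated)
Conditions: K2S2O8 (2.6 equiv, two portions), K2CO3/KHCO3 buffer (pH 10), H2O/MeCN 1:1, N2, dark, 15–20 °C, 48 h
Reagents that add atoms: potassium peroxydisulfate, [K+].[K+].[O-]S(=O)(=O)OOS(=O)(=O)[O-]
Why: Proposed new method: a double Elbs-type C–H sulfoxylation in which the 4'-phenolate of 3, the only phenol ionised at pH 10 (7-OH is capped, the chelated 5-OH needs pH above 11), attacks the peroxide O–O bond of peroxydisulfate first through C3, its vinylogous para carbon (the charge is relayed C1'–C2=C3–C4=O and loss of the acidic C3 proton restores the flavone), and then through C3', its ortho carbon, so that each new C–O bond arrives already capped as a sulfate monoester that resists over-oxidation and 4'-OH stays free; the closest known reaction type is the Elbs persulfate oxidation of phenolates, including its ortho variant on para-blocked electron-poor phenols (4-nitrophenol to nitrocatechol sulfate), whereas attack through the vinylogous C3 position of a flavone and the one-flask C3/C3' combination are not known; no stereocentre is formed.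

**Step 3**
Reactants: 5 dipotassium 7-O-benzylquercetin 3,3'-bissulfate
Product: 7 quercetin 3,3'-bissulfate, via dipotassium quercetin 3,3'-bissulfate 6 (not isolated)
Conditions: H2 (1 atm), Pd(OH)2/C, MeOH/H2O, rt; filter, strip MeOH; then aq. HCl (2.0 equiv), 0 °C, C18 desalting, freeze-dry
Reagents that add atoms: none
Why: Catalytic hydrogenolysis of the benzyl aryl ether (O-debenzylation) is chemoselective because aryl sulfate salts, phenols and the conjugated chromone C2=C3 bond are inert to H2 over Pd(OH)2/C at 1 atm, and cold stoichiometric HCl only protonates the two sulfate anions before desalting; no stereocentre is involved.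

**Compound list**
1 | apigenin, 5,7-dihydroxy-2-(4-hydroxyphenyl)-4H-chromen-4-one | O=c1cc(-c2ccc(O)cc2)oc2cc(O)cc(O)c12 | starting material
2 | benzyl bromide | BrCc1ccccc1 | starting material
3 | 7-O-benzylapigenin, 7-(benzyloxy)-5-hydroxy-2-(4-hydroxyphenyl)-4H-chromen-4-one | O=c1cc(-c2ccc(O)cc2)oc2cc(OCc3ccccc3)cc(O)c12 | intermediate
4 | potassium 7-O-benzylkaempferol 3-sulfate, potassium 7-(benzyloxy)-5-hydroxy-2-(4-hydroxyphenyl)-4-oxo-4H-chromen-3-yl sulfate | [K+].O=c1c(OS(=O)(=O)[O-])c(-c2ccc(O)cc2)oc2cc(OCc3ccccc3)cc(O)c12 | intermediate (not isolated)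
5 | dipotassium 7-O-benzylquercetin 3,3'-bissulfate, sulfate esters on O3 and O3', free 5-OH and 4'-OH, benzyl on O7 | [K+].[K+].O=c1c(OS(=O)(=O)[O-])c(-c2ccc(O)c(OS(=O)(=O)[O-])c2)oc2cc(OCc3ccccc3)cc(O)c12 | intermediate
6 | dipotassium quercetin 3,3'-bissulfate | [K+].[K+].O=c1c(OS(=O)(=O)[O-])c(-c2ccc(O)c(OS(=O)(=O)[O-])c2)oc2cc(O)cc(O)c12 | intermediate (not isolated)
7 | quercetin 3,3'-bissulfate, 5,7-dihydroxy-2-[4-hydroxy-3-(sulfooxy)phenyl]-4-oxo-4H-chromen-3-yl hydrogen sulfate, achiral | O=c1c(OS(=O)(=O)O)c(-c2ccc(O)c(OS(=O)(=O)O)c2)oc2cc(O)cc(O)c12 | target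

**Total step count:** 3. **Longest linear sequence:** 3 (1 → 3 → 5 → 7).

**Steps most likely to fail**

Step 2 (the new step, highest risk). Likely failures are sluggish ortho attack at C3' (Elbs yields are modest; 3 and 4 can be recovered and resubmitted), attack at C8 through traces of 5-phenolate, and a third sulfoxylation at C5'. The fallback uses only known chemistry and replaces C–H sulfoxylation by O-sulfation of a flavonol that already carries all its oxygens. It sets out from benzyl bromide 2 and comes back to the route at 6. Cheap purchased rutin F1 is treated with 2 (2.4 equiv) and K2CO3 in DMF, which alkylates only the acidic 7- and 4'-hydroxyls and gives 7,4'-di-O-benzylrutin F2. Refluxing 2 M HCl in EtOH/H2O removes the disaccharide and gives 7,4'-di-O-benzylquercetin F3. Excess SO3·NMe3 and K2CO3 in DMF at 60 °C sulfate the only two reactive hydroxyls (3 and 3'; 5-OH is chelated) and give dipotassium 7,4'-di-O-benzylquercetin 3,3'-bissulfate F4. Hydrogenolysis under the step 3 conditions then gives 6, which is protonated to 7 as in step 3.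

Step 1. The risk is over-alkylation at 4'-OH and a difficult separation of mono- and dibenzyl ethers. The fallback sets out from 1 and comes back at 3, using acetate-directed alkylation instead of pKa control. Ac2O/pyridine gives apigenin 5,7,4'-triacetate F5. Heating F5 with 2, K2CO3 and catalytic KI in dry acetone exchanges only the labile 7-acetate (the ester para to the pyranone carbonyl) for benzyl and gives 5,4'-di-O-acetyl-7-O-benzylapigenin F6. K2CO3 in MeOH then removes the two remaining acetates to give 3.

Step 3. The risks are partial reduction of the ring C double bond, slow hydrogenolysis of the dianionic substrate, and sulfate loss if the acid stage is not kept cold and short. The fallback avoids hydrogenolysis by changing the 7-O protecting group; it sets out from 1 and comes back at 6. Allyl bromide and K2CO3 in DMF give 7-O-allylapigenin F7. The step 2 sulfoxylation gives, through potassium 7-O-allylkaempferol 3-sulfate F8 (not isolated), dipotassium 7-O-allylquercetin 3,3'-bissulfate F9. Pd(PPh3)4 (5 mol %) and morpholine in DMF/H2O at rt transfer the allyl group to the amine under neutral, non-reducing conditions and give 6.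

**Further compounds**
F1 | step 2 | rutin (purchased), quercetin 3-O-[α-L-rhamnopyranosyl-(1→6)-β-D-glucopyranoside] | C[C@@H]1O[C@@H](OC[C@H]2O[C@@H](Oc3c(-c4ccc(O)c(O)c4)oc4cc(O)cc(O)c4c3=O)[C@H](O)[C@@H](O)[C@@H]2O)[C@H](O)[C@H](O)[C@H]1O
F2 | step 2 | 7,4'-di-O-benzylrutin | C[C@@H]1O[C@@H](OC[C@H]2O[C@@H](Oc3c(-c4ccc(OCc5ccccc5)c(O)c4)oc4cc(OCc5ccccc5)cc(O)c4c3=O)[C@H](O)[C@@H](O)[C@@H]2O)[C@H](O)[C@H](O)[C@H]1O
F3 | step 2 | 7,4'-di-O-benzylquercetin | O=c1c(O)c(-c2ccc(OCc3ccccc3)c(O)c2)oc2cc(OCc3ccccc3)cc(O)c12
F4 | step 2 | dipotassium 7,4'-di-O-benzylquercetin 3,3'-bissulfate | [K+].[K+].O=c1c(OS(=O)(=O)[O-])c(-c2ccc(OCc3ccccc3)c(OS(=O)(=O)[O-])c2)oc2cc(OCc3ccccc3)cc(O)c12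
F5 | step 1 | apigenin 5,7,4'-triacetate | O=c1cc(-c2ccc(OC(C)=O)cc2)oc2cc(OC(C)=O)cc(OC(C)=O)c12
F6 | step 1 | 5,4'-di-O-acetyl-7-O-benzylapigenin | O=c1cc(-c2ccc(OC(C)=O)cc2)oc2cc(OCc3ccccc3)cc(OC(C)=O)c12
F7 | step 3 | 7-O-allylapigenin | O=c1cc(-c2ccc(O)cc2)oc2cc(OCC=C)cc(O)c12
F8 | step 3 | potassium 7-O-allylkaempferol 3-sulfate (not isolated) | [K+].O=c1c(OS(=O)(=O)[O-])c(-c2ccc(O)cc2)oc2cc(OCC=C)cc(O)c12
F9 | step 3 | dipotassium 7-O-allylquercetin 3,3'-bissulfate | [K+].[K+].O=c1c(OS(=O)(=O)[O-])c(-c2ccc(O)c(OS(=O)(=O)[O-])c2)oc2cc(OCC=C)cc(O)c12
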